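**Retrosynthetic overview**
1. The ester C6–O bond is made last: vanillic acid 13 displaces the activated carbamate oxygen of 12 at C-6 with inversion, which sets the trans O/isopropyl relationship.
2. 12 comes from ketone 8 by methyl addition, convex-face hydrogenation of the two trisubstituted C=C bonds (sets C-7, and C-6 as the cis epimer) and syn-dehydration.
3. 8 comes from diazoketone 6 by an enantioselective intramolecular Buchner reaction that sets C-8a.
4. 6 comes from thymol 1: para Friedel–Crafts addition to methyl vinyl ketone 2, O-carbamoylation, diazo transfer.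
5. Ring order: both carbocycles form in the Buchner step (five-membered ring by carbenoid closure, seven-membered ring by expansion of the thymol benzene ring).

Assumption: locants follow the azulene numbering of the names (C-6 carries the oxygen, C-7 the isopropyl group, C-8a is the ring-fusion CH, C3a=C4 is the tetrasubstituted alkene); the target SMILES corresponds to (6S,7R,8aR).

**Step 1**
Reactants: 1 thymol; 2 methyl vinyl ketone
Product: 3 4-[4-hydroxy-2-methyl-5-(propan-2-yl)phenyl]butan-2-one
Conditions: CF3SO3H (5 mol %), toluene, 0 → 25 °C, slow addition of 2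
Reagents that add atoms: none
Why: Acid-catalysed Friedel–Crafts conjugate alkylation (hydroarylation of the enone); the OH group directs to its para position, the least hindered activated site of thymol, so the chain enters ortho to the ring methyl group and no stereocentre is formed.

**Step 2**
Reactants: 3 4-[4-hydroxy-2-methyl-5-(propan-2-yl)phenyl]butan-2-one
Product: 4 5-methyl-4-(3-oxobutyl)-2-(propan-2-yl)phenyl diethylcarbamate
Conditions: Et2NCOCl, K2CO3, MeCN, 80 °C
Reagents that add atoms: N,N-diethylcarbamoyl chloride, CCN(CC)C(Cl)=O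
Why: O-Carbamoylation of the phenoxide (acyl substitution); the diethylcarbamate survives amide bases, carbenoids, organocerium reagents and hydrogenation, and is kept until it becomes the leaving group in step 8.

**Step 3**
Reactants: 4 5-methyl-4-(3-oxobutyl)-2-(propan-2-yl)phenyl diethylcarbamate
Product: 6 4-(4-diazo-3-oxobutyl)-5-methyl-2-(propan-2-yl)phenyl diethylcarbamate, via trifluoroacetyl diketone 5 (not isolated)
Conditions: LiN(SiMe3)2, THF, −78 °C; CF3CO2CH2CF3; aq. HCl; then MsN3, Et3N, H2O, MeCN, 25 °C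
Reagents that add atoms: methanesulfonyl azide, CS(=O)(=O)N=[N+]=[N-]
Why: Danheiser detrifluoroacetylative diazo transfer: kinetic deprotonation of the methyl group, Claisen trifluoroacetylation to 5, then Regitz diazo transfer with loss of the trifluoroacetyl group, which places the diazo group on the terminal carbon only.

**Step 4**
Reactants: 6 4-(4-diazo-3-oxobutyl)-5-methyl-2-(propan-2-yl)phenyl diethylcarbamate
Product: 8 (8aS)-4-methyl-1-oxo-7-(propan-2-yl)-1,2,3,8a-tetrahydroazulen-6-yl diethylcarbamate, via norcaradiene 7 (not isolated)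
Conditions: [Cu(MeCN)4]PF6 (5 mol %), 2,2′-(propane-2,2-diyl)bis[(4R)-4-phenyl-4,5-dihydrooxazole] (6 mol %), NaB[C6H3(CF3)2]4 (6 mol %), CH2Cl2, 40 °C, slow addition; 8 used directly
Reagents that add atoms: none
Why: Intramolecular Buchner reaction: the copper carbenoid cyclopropanates the ipso/ortho-H bond (the ortho-methyl side is blocked), closing the five-membered ring, and 6π electrocyclic opening of norcaradiene 7 expands the benzene ring to the cycloheptatriene; the chiral bis(oxazoline) ligand (antipode chosen to give 8aS) selects the arene face and sets C-8a.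

**Step 5**
Reactants: 8 (8aS)-4-methyl-1-oxo-7-(propan-2-yl)-1,2,3,8a-tetrahydroazulen-6-yl diethylcarbamate
Product: 9 (1R,8aS)-1-hydroxy-1,4-dimethyl-7-(propan-2-yl)-1,2,3,8a-tetrahydroazulen-6-yl diethylcarbamate
Conditions: MeMgBr, CeCl3, THF, −78 °C; aq. NH4Cl
Reagents that add atoms: methylmagnesium bromide, C[Mg]Br
Why: Organocerium 1,2-addition, non-basic so the acidic H-8a is not removed and the enol carbamate is untouched; the methyl group enters the ketone face syn to H-8a (anti to ring carbon C-8), giving the 1R carbinol with OH trans to H-8a.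

**Step 6**
Reactants: 9 (1R,8aS)-1-hydroxy-1,4-dimethyl-7-(propan-2-yl)-1,2,3,8a-tetrahydroazulen-6-yl diethylcarbamate
Product: 10 (1R,6R,7R,8aS)-1-hydroxy-1,4-dimethyl-7-(propan-2-yl)-1,2,3,5,6,7,8,8a-octahydroazulen-6-yl diethylcarbamate
Conditions: H2 (20 atm), RhCl(PPh3)3 (10 mol %), toluene–EtOH, 40 °C
Reagents that add atoms: none
Why: Homogeneous hydrogenation that reduces the two trisubstituted C=C bonds but not the tetrasubstituted C3a=C4 bond; the cycloheptatriene boat carries H-8a axially on its concave face, so H2 adds on the open convex face and the second addition is anti to the newly created substituent, placing H-6 and H-7 cis to each other and trans to H-8a (6R,7R, oxygen cis to isopropyl).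

**Step 7**
Reactants: 10 (1R,6R,7R,8aS)-1-hydroxy-1,4-dimethyl-7-(propan-2-yl)-1,2,3,5,6,7,8,8a-octahydroazulen-6-yl diethylcarbamate
Product: 12 (6R,7R,8aR)-1,4-dimethyl-7-(propan-2-yl)-3,5,6,7,8,8a-hexahydroazulen-6-yl diethylcarbamate, via sulfamate ester 11 (not isolated)
Conditions: MeO2C–N(−)–SO2–N(+)Et3 (Burgess reagent), toluene, 50 °C
Reagents that add atoms: none
Why: Burgess dehydration by syn (Ei) elimination through 11: the OH is trans to H-8a, so that hydrogen cannot be lost and the endocyclic trisubstituted C1=C2 alkene forms from a syn C-2 hydrogen, leaving C-8a and the skipped diene intact.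

**Step 8**
Reactants: 12 (6R,7R,8aR)-1,4-dimethyl-7-(propan-2-yl)-3,5,6,7,8,8a-hexahydroazulen-6-yl diethylcarbamate; 13 vanillic acid (4-hydroxy-3-methoxybenzoic acid)
Product: 16 (6S,7R,8aR)-1,4-dimethyl-7-(propan-2-yl)-3,5,6,7,8,8a-hexahydroazulen-6-yl 4-hydroxy-3-methoxybenzoate, via triflyloxyiminium triflate 14 (not isolated), via isouronium triflate 15 (not isolated)
Conditions: Tf2O (1.05 equiv), 2,6-di-tert-butylpyridine, CH2Cl2, −78 °C; pyrrolidine (1.0 equiv), −78 → −30 °C; then 13 (1.5 equiv), iPr2NEt (1.5 equiv), MeCN, −30 → 40 °C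
Reagents that add atoms: none
Why: Proposed new method: the tertiary carbamate serves as a latent leaving group — Tf2O O-sulfonylates the carbamate carbonyl (as in amide activation) to give 14, pyrrolidine displaces triflate at the iminium carbon (as in amidine synthesis from activated amides) to give the O-alkylisouronium salt 15 whose central carbon is no longer electrophilic, and the carboxylate of 13 (the only anion formed with one equivalent of base, so the phenol stays free) attacks C-6 by SN2 with the neutral tetraalkylurea as nucleofuge, forming the ester C–O bond with inversion (6R → 6S, oxygen trans to isopropyl) while no free alcohol is present that could be acylated with retention; the closest known reaction types are the inverting esterification of carboxylic acids by O-alkylisoureas and the Mitsunobu displacement of alkoxyphosphonium salts.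

**Compound list**
1 | thymol, 5-methyl-2-(propan-2-yl)phenol | Cc1ccc(C(C)C)c(O)c1 | starting material
2 | methyl vinyl ketone, but-3-en-2-one | CC(=O)C=C | starting material
3 | 4-[4-hydroxy-2-methyl-5-(propan-2-yl)phenyl]butan-2-one | CC(=O)CCc1cc(C(C)C)c(O)cc1C | intermediate
4 | 5-methyl-4-(3-oxobutyl)-2-(propan-2-yl)phenyl diethylcarbamate | CCN(CC)C(=O)Oc1cc(C)c(CCC(C)=O)cc1C(C)C | intermediate
5 | 5-methyl-2-(propan-2-yl)-4-(6,6,6-trifluoro-3,5-dioxohexyl)phenyl diethylcarbamate (not isolated) | CCN(CC)C(=O)Oc1cc(C)c(CCC(=O)CC(=O)C(F)(F)F)cc1C(C)C | intermediate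
6 | 4-(4-diazo-3-oxobutyl)-5-methyl-2-(propan-2-yl)phenyl diethylcarbamate | CCN(CC)C(=O)Oc1cc(C)c(CCC(=O)C=[N+]=[N-])cc1C(C)C | intermediate
7 | norcaradiene valence isomer of 8: cyclopropane spanning the former ipso carbon, the former ortho CH and the carbenoid CH, cis-fused to the cyclopentanone and to the cyclohexadiene, carbenoid carbon configured as C-8a of 8 (not isolated) | CC1=CC(OC(=O)N(CC)CC)=C(C(C)C)[C@H]2[C@@H]3C(=O)CC[C@]123 | intermediate
8 | (8aS)-4-methyl-1-oxo-7-(propan-2-yl)-1,2,3,8a-tetrahydroazulen-6-yl diethylcarbamate | CCN(CC)C(=O)OC1=CC(C)=C2CCC(=O)[C@H]2C=C1C(C)C | intermediate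
9 | (1R,8aS)-1-hydroxy-1,4-dimethyl-7-(propan-2-yl)-1,2,3,8a-tetrahydroazulen-6-yl diethylcarbamate | CCN(CC)C(=O)OC1=CC(C)=C2CC[C@@](C)(O)[C@H]2C=C1C(C)C | intermediate
10 | (1R,6R,7R,8aS)-1-hydroxy-1,4-dimethyl-7-(propan-2-yl)-1,2,3,5,6,7,8,8a-octahydroazulen-6-yl diethylcarbamate | CCN(CC)C(=O)O[C@@H]1CC(C)=C2CC[C@@](C)(O)[C@H]2C[C@@H]1C(C)C | intermediate
11 | triethylammonium salt of the N-(methoxycarbonyl)sulfamate ester of the tertiary alcohol 10 (not isolated) | CCN(CC)C(=O)O[C@@H]1CC(C)=C2CC[C@@](C)(OS(=O)(=O)[N-]C(=O)OC)[C@H]2C[C@@H]1C(C)C.CC[NH+](CC)CC | intermediate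
12 | (6R,7R,8aR)-1,4-dimethyl-7-(propan-2-yl)-3,5,6,7,8,8a-hexahydroazulen-6-yl diethylcarbamate | CCN(CC)C(=O)O[C@@H]1CC(C)=C2CC=C(C)[C@H]2C[C@@H]1C(C)C | intermediate
13 | vanillic acid, 4-hydroxy-3-methoxybenzoic acid | COc1cc(C(=O)O)ccc1O | starting material
14 | N,N-diethyl-(alkoxy)(trifluoromethanesulfonyloxy)methaniminium triflate from 12, alkoxy = the (6R,7R,8aR)-hexahydroazulen-6-yloxy group (not isolated) | CC[N+](CC)=C(OS(=O)(=O)C(F)(F)F)O[C@@H]1CC(C)=C2CC=C(C)[C@H]2C[C@@H]1C(C)C.[O-]S(=O)(=O)C(F)(F)F | intermediate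
15 | O-[(6R,7R,8aR)-hexahydroazulen-6-yl]-N,N-diethyl-N′,N′-tetramethyleneisouronium triflate (not isolated) | CC[N+](CC)=C(N1CCCC1)O[C@@H]2CC(C)=C3CC=C(C)[C@H]3C[C@@H]2C(C)C.[O-]S(=O)(=O)C(F)(F)F | intermediate
16 | (6S,7R,8aR)-1,4-dimethyl-7-(propan-2-yl)-3,5,6,7,8,8a-hexahydroazulen-6-yl 4-hydroxy-3-methoxybenzoate | COc1cc(C(=O)O[C@H]2CC(C)=C3CC=C(C)[C@H]3C[C@@H]2C(C)C)ccc1O | target

**Totals**
Total steps: 8. Longest linear sequence: 8 (1 → 16).

**Three steps most likely to fail**

Step 8 (the proposed carbamate-to-isouronium displacement). The hindered C-6 centre may undergo E2 elimination towards the diene conjugated with C3a=C4, or ionise with participation of that double bond. The fallback uses known chemistry only, sets out from 12 and returns at 16. LiAlH4 (THF, 65 °C) cleaves the carbamate to (6R,7R,8aR)-1,4-dimethyl-7-(propan-2-yl)-3,5,6,7,8,8a-hexahydroazulen-6-ol F4. Ph2PCl, Et3N and DMAP (THF, 0 °C) convert it into (6R,7R,8aR)-1,4-dimethyl-7-(propan-2-yl)-3,5,6,7,8,8a-hexahydroazulen-6-yl diphenylphosphinite F5. A Mukaiyama oxidation–reduction condensation of F5 with 4-acetoxy-3-methoxybenzoic acid and 2,6-dimethyl-1,4-benzoquinone (CH2Cl2, 25 °C) forms the ester with inversion, (6S,7R,8aR)-1,4-dimethyl-7-(propan-2-yl)-3,5,6,7,8,8a-hexahydroazulen-6-yl 4-acetoxy-3-methoxybenzoate F6. K2CO3 in MeOH (0 °C) then removes only the phenolic acetate and gives 16.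

Step 6 (one-pot double hydrogenation). RhCl(PPh3)3 may be too slow on trisubstituted alkenes, or face selectivity may erode after the first addition. The fallback sets out from 9 and returns at 10, splitting the reduction into two stages under different control. [Rh(C8H12)(Ph2P(CH2)4PPh2)]BF4 with H2 (3 atm, CH2Cl2) hydrogenates only the C=C bond that can chelate through the carbamate carbonyl, giving the allylic carbamate (1R,6R,8aS)-1-hydroxy-1,4-dimethyl-7-(propan-2-yl)-1,2,3,5,6,8a-hexahydroazulen-6-yl diethylcarbamate F1. The remaining trisubstituted C7=C8 bond is then reduced over Rh on Al2O3 (H2 1 atm, EtOAc) from the face anti to the carbamate, giving 10.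

Step 7 (Burgess dehydration). Ionisation of the tertiary sulfamate could give the exocyclic methylene isomer or the diene conjugated through C-8a. The fallback sets out from 8 and returns at 12, replacing addition/dehydration by cross-coupling. Ketone 8 is hydrogenated as in step 6 (H2, RhCl(PPh3)3) to (6R,7R,8aS)-4-methyl-1-oxo-7-(propan-2-yl)-1,2,3,5,6,7,8,8a-octahydroazulen-6-yl diethylcarbamate F2. Kinetic deprotonation at C-2 with LiN(iPr)2 (THF, −78 °C) and trapping with N-(5-chloropyridin-2-yl)bis(trifluoromethanesulfonyl)imide gives the enol triflate (6R,7R,8aS)-4-methyl-7-(propan-2-yl)-1-[(trifluoromethanesulfonyl)oxy]-3,5,6,7,8,8a-hexahydroazulen-6-yl diethylcarbamate F3. Negishi methylation (MeZnCl, Pd(PPh3)4, THF, 40 °C) gives 12. The weak point of this fallback is competing deprotonation at the allylic C-8a.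

**Further compounds**
F1 | step 6 | (1R,6R,8aS)-1-hydroxy-1,4-dimethyl-7-(propan-2-yl)-1,2,3,5,6,8a-hexahydroazulen-6-yl diethylcarbamate | CCN(CC)C(=O)O[C@@H]1CC(C)=C2CC[C@@](C)(O)[C@H]2C=C1C(C)C
F2 | step 7 | (6R,7R,8aS)-4-methyl-1-oxo-7-(propan-2-yl)-1,2,3,5,6,7,8,8a-octahydroazulen-6-yl diethylcarbamate | CCN(CC)C(=O)O[C@@H]1CC(C)=C2CCC(=O)[C@H]2C[C@@H]1C(C)C
F3 | step 7 | (6R,7R,8aS)-4-methyl-7-(propan-2-yl)-1-[(trifluoromethanesulfonyl)oxy]-3,5,6,7,8,8a-hexahydroazulen-6-yl diethylcarbamate | CCN(CC)C(=O)O[C@@H]1CC(C)=C2CC=C(OS(=O)(=O)C(F)(F)F)[C@H]2C[C@@H]1C(C)C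
F4 | step 8 | (6R,7R,8aR)-1,4-dimethyl-7-(propan-2-yl)-3,5,6,7,8,8a-hexahydroazulen-6-ol | O[C@@H]1CC(C)=C2CC=C(C)[C@H]2C[C@@H]1C(C)C
F5 | step 8 | (6R,7R,8aR)-1,4-dimethyl-7-(propan-2-yl)-3,5,6,7,8,8a-hexahydroazulen-6-yl diphenylphosphinite | P(c1ccccc1)(c2ccccc2)O[C@@H]3CC(C)=C4CC=C(C)[C@H]4C[C@@H]3C(C)C
F6 | step 8 | (6S,7R,8aR)-1,4-dimethyl-7-(propan-2-yl)-3,5,6,7,8,8a-hexahydroazulen-6-yl 4-acetoxy-3-methoxybenzoate | COc1cc(C(=O)O[C@H]2CC(C)=C3CC=C(C)[C@H]3C[C@@H]2C(C)C)ccc1OC(C)=O
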